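**Strategy.** Everything rests on disconnecting the C1–C2 bond of the quinone ring (C1 carbonyl beside C6–Me, C2 bearing OH beside the C3 side chain). The key step exploits the oxygens on C1, C2 and C4: the ring is treated as a pentasubstituted phenol made by 6π-electrocyclisation of a dienylketene whose carbonyl carbon becomes C2–OH and whose enol-ether terminus becomes C1. The precursor is a 4-chlorocyclobutenone (from an ynol ether and dichloroketene); palladium-catalysed coupling with a β-ethoxyalkenylstannane and opening of the strained ring join both fragments and build the arene in one operation. Chlorination at C5, hydrozirconation–iodination, Nozaki–Hiyama–Kishi union with the keto-aldehyde and oxidation to the quinone follow.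

Key step: step 11

Assumption: stannane 13 is drawn as the Z isomer expected from anti radical hydrostannation; the E isomer would converge on the same phenol 23, because the enol-ether geometry is lost on aromatisation.

**Step 1**
Reactants: 1 propanal; 2 but-3-en-2-one
Product: 3 (2R)-2-methyl-5-oxohexanal
Conditions: (S)-2-[methoxy(diphenyl)methyl]pyrrolidine (5 mol %), ethyl 3,4-dihydroxybenzoate (20 mol %), neat, 4 °C
Reagents that add atoms: none
Why: Enamine-catalysed Michael addition of the aldehyde to the enone, in which the diphenylmethyl ether group shields one face of the E-enamine so that the 2R aldehyde should result.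

**Step 2**
Reactants: 3 (2R)-2-methyl-5-oxohexanal
Product: 4 (4R)-4-methylcyclohex-2-en-1-one
Conditions: LiOH (0.2 equiv), i-PrOH, 23 °C
Reagents that add atoms: none
Why: Intramolecular aldol condensation of the methyl ketone onto the aldehyde closes the cyclohexenone, and the stereocenter, no longer alpha to a carbonyl once the aldol has occurred, should survive the mild base.

**Step 3**
Reactants: 4 (4R)-4-methylcyclohex-2-en-1-one
Product: 6 (4R)-3,4-dimethylcyclohex-2-en-1-one, via silyl enol ether 5 (not isolated)
Conditions: MeMgBr, CuBr·SMe2 (5 mol %), Me3SiCl, HMPA, THF, −78 °C; then Pd(OAc)2 (10 mol %), O2 (1 atm), DMSO, 25 °C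
Reagents that add atoms: methylmagnesium bromide C[Mg]Br
Why: Copper-catalysed conjugate methylation with silyl trapping gives the regiodefined enol ether, and Saegusa–Ito oxidation re-forms the C2=C3 double bond, now carrying the C3 methyl, without touching C4.

**Step 4**
Reactants: 6 (4R)-3,4-dimethylcyclohex-2-en-1-one
Product: 7 trimethyl{[(3S,4R)-3,4-dimethyl-3-(prop-2-en-1-yl)cyclohex-1-en-1-yl]oxy}silane
Conditions: allylMgBr, CuBr·SMe2 (1.2 equiv), Me3SiCl, THF, −78 °C; Et3N, pentane work-up
Reagents that add atoms: allylmagnesium bromide C=CC[Mg]Br; chlorotrimethylsilane C[Si](C)(C)Cl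
Why: Chlorosilane-accelerated conjugate addition of allylcopper to the β,β-disubstituted enone should deliver the allyl group anti to the C4 methyl, setting the quaternary center with its methyl cis to the C4 methyl, and the enolate is trapped regiospecifically.

**Step 5**
Reactants: 7 trimethyl{[(3S,4R)-3,4-dimethyl-3-(prop-2-en-1-yl)cyclohex-1-en-1-yl]oxy}silane
Product: 9 (2R,3S,4R)-2,3,4-trimethyl-3-(prop-2-en-1-yl)cyclohexan-1-one, via lithium enolate 8 (not isolated)
Conditions: MeLi, THF, 0 °C; MeI, HMPA, −78 to 0 °C; then NaOMe, MeOH, 25 °C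
Reagents that add atoms: iodomethane CI
Why: Methyllithium cleaves the silyl enol ether to the regiodefined enolate, which is C-methylated at C2 (enolate alkylation), and methoxide equilibration should place the epimerisable C2 methyl equatorial, cis to the quaternary methyl (2R).

**Step 6**
Reactants: 9 (2R,3S,4R)-2,3,4-trimethyl-3-(prop-2-en-1-yl)cyclohexan-1-one
Product: 11 2-[(1S,2R,6R)-1,2,6-trimethyl-3-oxocyclohexyl]acetaldehyde, via ozonide 10 (not isolated)
Conditions: O3, CH2Cl2, −78 °C; then PPh3, −78 to 25 °C
Reagents that add atoms: ozone [O-][O+]=O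
Why: Ozonolysis of the terminal alkene with reductive work-up gives the aldehyde under neutral conditions that leave the ketone and the three stereocenters untouched.

**Step 7**
Reactants: 12 1-ethoxyprop-1-yne
Product: 13 tributyl[(1Z)-1-ethoxyprop-1-en-2-yl]stannane
Conditions: Bu3SnH, AIBN (5 mol %), neat, 70 °C
Reagents that add atoms: tributyltin hydride CCCC[SnH](CCCC)CCCC
Why: Radical hydrostannation, in which the stannyl radical adds to the carbon β to oxygen (oxygen-stabilised vinyl radical) and kinetic anti addition should give mainly the Z β-stannyl enol ether.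

**Step 8**
Reactants: 14 ethoxyethyne; 15 1-bromobut-2-yne
Product: 17 1-ethoxyhexa-1,4-diyne, via lithium ethoxyacetylide 16 (not isolated)
Conditions: n-BuLi, THF, −78 °C; then 15, HMPA, −78 to 0 °C
Reagents that add atoms: none
Why: SN2 alkylation of the lithium alkoxyacetylide at the primary propargylic bromide (acetylide alkylation), HMPA raising nucleophilicity and favouring direct over allenic substitution.

**Step 9**
Reactants: 17 1-ethoxyhexa-1,4-diyne
Product: 18 2-(but-2-yn-1-yl)-4,4-dichloro-3-ethoxycyclobut-2-en-1-one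
Conditions: Cl3CCOCl, Zn–Cu couple, Et2O–DME, 0 to 25 °C
Reagents that add atoms: trichloroacetyl chloride ClC(=O)C(Cl)(Cl)Cl
Why: [2+2] cycloaddition of dichloroketene with the electron-rich ynol ether triple bond, whose carbon β to oxygen attacks the ketene carbonyl carbon and so fixes the 2-alkyl-3-ethoxy pattern, while the unactivated internal alkyne reacts far more slowly.

**Step 10**
Reactants: 18 2-(but-2-yn-1-yl)-4,4-dichloro-3-ethoxycyclobut-2-en-1-one
Product: 19 2-(but-2-yn-1-yl)-4-chloro-3-ethoxycyclobut-2-en-1-one (racemic)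
Conditions: Zn dust (1.1 equiv), AcOH, TMEDA, EtOH, −10 °C
Reagents that add atoms: none
Why: Reductive dehalogenation of the α,α-dichloroketone should stop at the monochloride with one equivalent of zinc at low temperature, because the second C–Cl bond is reduced more slowly.

**Step 11**
Reactants: 19 2-(but-2-yn-1-yl)-4-chloro-3-ethoxycyclobut-2-en-1-one; 13 tributyl[(1Z)-1-ethoxyprop-1-en-2-yl]stannane
Product: 23 2-(but-2-yn-1-yl)-3,6-diethoxy-5-methylphenol, via alkenylcyclobutenone 20 (not isolated), via dienylketene 21 (not isolated), via cyclohexadienone 22 (not isolated)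
Conditions: PdCl2(PhCN)2 (5 mol %), tri(2-furyl)phosphine (10 mol %), CuI (10 mol %), dioxane, 50 °C, then 100 °C
Reagents that add atoms: none
Why: Zerovalent palladium inserts into the allylic C4–Cl bond of 19, Stille transmetalation with 13 and reductive elimination give alkenylcyclobutenone 20, whose strained ring opens thermally by 4π-conrotation (cleavage of its C1–C4 bond) to dienylketene 21; 6π-electrocyclisation then bonds the ketene carbon (future C2–OH of the quinone) to the enol-ether carbon (future C1), and enolisation of dienone 22 gives the phenol. The closest known reaction type is the palladium-catalysed coupling of 4-chlorocyclobutenones with alkenylstannanes that ends in phenol formation, its pericyclic half being the cyclobutenone ring expansion of the Danheiser benzannulation. The only ring closed is the six-membered carbocycle, by thermal disrotatory 6π-electrocyclisation of the (3E)-dienylketene. No stereocenter persists: C4 of 20 and C6 of 22 are transient and are erased by ring opening and aromatisation, so the racemic nature of 19 is irrelevant. The step needs coupling at C4 without allylic transposition to C2, which retention of the vinylogous-ester conjugation should secure, and inward rotation of the alkenyl group on ring opening, which is secured because the outward-rotated ketene can only revert to 20 whereas the inward isomer is drained irreversibly by cyclisation and aromatisation. The substitution pattern of 23 follows from connectivity alone: the ynol-ether carbons become C3 and C4, the stannane carbons C6 and C1, and the chloride-bearing carbon becomes the still unsubstituted C5.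

**Step 12**
Reactants: 23 2-(but-2-yn-1-yl)-3,6-diethoxy-5-methylphenol
Product: 24 2-(but-2-yn-1-yl)-4-chloro-3,6-diethoxy-5-methylphenol
Conditions: N-chlorosuccinimide, MeCN, 0 °C
Reagents that add atoms: N-chlorosuccinimide ClN1C(=O)CCC1=O
Why: Electrophilic aromatic chlorination at the only free ring position, para to the phenol OH and ortho to an ethoxy group, with the internal alkyne inert to the reagent.

**Step 13**
Reactants: 24 2-(but-2-yn-1-yl)-4-chloro-3,6-diethoxy-5-methylphenol
Product: 26 4-chloro-3,6-diethoxy-2-[(2E)-3-iodobut-2-en-1-yl]-5-methylphenol, via alkenylzirconocene 25 (not isolated)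
Conditions: Cp2Zr(H)Cl (2.5 equiv), THF, 25 to 45 °C; then I2, 0 °C
Reagents that add atoms: iodine II
Why: Syn hydrozirconation of the internal alkyne should place zirconium on the less hindered methyl-bearing carbon after equilibration with excess hydride (one equivalent is consumed by the phenol), and iodinolysis with retention gives the E iodide.

**Step 14**
Reactants: 26 4-chloro-3,6-diethoxy-2-[(2E)-3-iodobut-2-en-1-yl]-5-methylphenol; 11 2-[(1S,2R,6R)-1,2,6-trimethyl-3-oxocyclohexyl]acetaldehyde
Product: 28 4-chloro-3,6-diethoxy-2-{(2E,4S)-4-hydroxy-3-methyl-5-[(1S,2R,6R)-1,2,6-trimethyl-3-oxocyclohexyl]pent-2-en-1-yl}-5-methylphenol, via alkenylchromium dichloride 27 (not isolated)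
Conditions: CrCl2 (4 equiv), NiCl2 (2 mol %), chiral oxazoline–sulfonamide ligand (valine-derived, 4.4 equiv), Et3N, THF, 25 °C
Reagents that add atoms: none
Why: Nozaki–Hiyama–Kishi coupling, in which the nickel-catalysed alkenylchromium species forms with retention of geometry and adds to the aldehyde far faster than to the hindered ketone, the ligand enantiomer on chromium being chosen to direct attack to the Re face and so set the 4S carbinol (reagent control).

**Step 15**
Reactants: 28 4-chloro-3,6-diethoxy-2-{(2E,4S)-4-hydroxy-3-methyl-5-[(1S,2R,6R)-1,2,6-trimethyl-3-oxocyclohexyl]pent-2-en-1-yl}-5-methylphenol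
Product: 29 5-chloro-2-hydroxy-3-{(2E,4S)-4-hydroxy-3-methyl-5-[(1S,2R,6R)-1,2,6-trimethyl-3-oxocyclohexyl]pent-2-en-1-yl}-6-methylcyclohexa-2,5-diene-1,4-dione
Conditions: (NH4)2Ce(NO3)6 (2.5 equiv), MeCN–H2O, 0 °C
Reagents that add atoms: water O
Why: Oxidative de-ethylation of the para-diethoxyarene by tetravalent cerium with water as the oxygen source should give the para-quinone and leave the C2 hydroxyl, and any ortho-quinone ethyl vinylogous ester formed by the alternative pathway hydrolyses in the acidic medium to the same hydroxyquinone.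

**Compound list**

1 | propanal | CCC=O | starting material
2 | but-3-en-2-one | CC(=O)C=C | starting material
3 | (2R)-2-methyl-5-oxohexanal | O=C[C@H](C)CCC(C)=O | intermediate
4 | (4R)-4-methylcyclohex-2-en-1-one | O=C1C=C[C@H](C)CC1 | intermediate
5 | trimethyl{[(3S,4R)-3,4-dimethylcyclohex-1-en-1-yl]oxy}silane | C[Si](C)(C)OC1=C[C@@H](C)[C@H](C)CC1 | intermediate
6 | (4R)-3,4-dimethylcyclohex-2-en-1-one | O=C1C=C(C)[C@H](C)CC1 | intermediate
7 | trimethyl{[(3S,4R)-3,4-dimethyl-3-(prop-2-en-1-yl)cyclohex-1-en-1-yl]oxy}silane | C[Si](C)(C)OC1=C[C@](CC=C)(C)[C@H](C)CC1 | intermediate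
8 | lithium (3S,4R)-3,4-dimethyl-3-(prop-2-en-1-yl)cyclohex-1-en-1-olate | [Li]OC1=C[C@](CC=C)(C)[C@H](C)CC1 | intermediate
9 | (2R,3S,4R)-2,3,4-trimethyl-3-(prop-2-en-1-yl)cyclohexan-1-one | C=CC[C@@]1(C)[C@H](C)CCC(=O)[C@@H]1C | intermediate
10 | 3-{[(1S,2R,6R)-1,2,6-trimethyl-3-oxocyclohexyl]methyl}-1,2,4-trioxolane | C1OC(C[C@@]2(C)[C@H](C)CCC(=O)[C@@H]2C)OO1 | intermediate
11 | 2-[(1S,2R,6R)-1,2,6-trimethyl-3-oxocyclohexyl]acetaldehyde | O=CC[C@@]1(C)[C@H](C)CCC(=O)[C@@H]1C | intermediate
12 | 1-ethoxyprop-1-yne | CCOC#CC | starting material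
13 | tributyl[(1Z)-1-ethoxyprop-1-en-2-yl]stannane | CCO/C=C(/C)[Sn](CCCC)(CCCC)CCCC | intermediate
14 | ethoxyethyne | CCOC#C | starting material
15 | 1-bromobut-2-yne | CC#CCBr | starting material
16 | lithium ethoxyacetylide | CCOC#C[Li] | intermediate
17 | 1-ethoxyhexa-1,4-diyne | CCOC#CCC#CC | intermediate
18 | 2-(but-2-yn-1-yl)-4,4-dichloro-3-ethoxycyclobut-2-en-1-one | CCOC1=C(CC#CC)C(=O)C1(Cl)Cl | intermediate
19 | 2-(but-2-yn-1-yl)-4-chloro-3-ethoxycyclobut-2-en-1-one (racemic) | CCOC1=C(CC#CC)C(=O)C1Cl | intermediate
20 | 2-(but-2-yn-1-yl)-3-ethoxy-4-[(1Z)-1-ethoxyprop-1-en-2-yl]cyclobut-2-en-1-one (racemic) | CCO/C=C(/C)C1C(=O)C(CC#CC)=C1OCC | intermediate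
21 | (3E,5Z)-2-(but-2-yn-1-yl)-3,6-diethoxy-5-methylhexa-1,3,5-trien-1-one | O=C=C(CC#CC)/C(OCC)=C\C(C)=C/OCC | intermediate
22 | 2-(but-2-yn-1-yl)-3,6-diethoxy-5-methylcyclohexa-2,4-dien-1-one (racemic) | CCOC1C(C)=CC(OCC)=C(CC#CC)C1=O | intermediate
23 | 2-(but-2-yn-1-yl)-3,6-diethoxy-5-methylphenol | CCOc1cc(C)c(OCC)c(O)c1CC#CC | intermediate
24 | 2-(but-2-yn-1-yl)-4-chloro-3,6-diethoxy-5-methylphenol | CCOc1c(Cl)c(C)c(OCC)c(O)c1CC#CC | intermediate
25 | O-zirconated chloro[(2E)-4-(3-chloro-2,5-diethoxy-6-hydroxy-4-methylphenyl)but-2-en-2-yl]zirconocene | C/C(=C\Cc1c(O[Zr](Cl)(C2C=CC=C2)C2C=CC=C2)c(OCC)c(C)c(Cl)c1OCC)[Zr](Cl)(C1C=CC=C1)C1C=CC=C1 | intermediate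
26 | 4-chloro-3,6-diethoxy-2-[(2E)-3-iodobut-2-en-1-yl]-5-methylphenol | CCOc1c(Cl)c(C)c(OCC)c(O)c1C/C=C(\C)I | intermediate
27 | dichloro[(2E)-4-(3-chloro-2,5-diethoxy-6-hydroxy-4-methylphenyl)but-2-en-2-yl]chromium | CCOc1c(Cl)c(C)c(OCC)c(O)c1C/C=C(\C)[Cr](Cl)Cl | intermediate
28 | 4-chloro-3,6-diethoxy-2-{(2E,4S)-4-hydroxy-3-methyl-5-[(1S,2R,6R)-1,2,6-trimethyl-3-oxocyclohexyl]pent-2-en-1-yl}-5-methylphenol | CCOc1c(Cl)c(C)c(OCC)c(O)c1C/C=C(\C)[C@@H](O)C[C@@]1(C)[C@H](C)CCC(=O)[C@@H]1C | intermediate
29 | 5-chloro-2-hydroxy-3-{(2E,4S)-4-hydroxy-3-methyl-5-[(1S,2R,6R)-1,2,6-trimethyl-3-oxocyclohexyl]pent-2-en-1-yl}-6-methylcyclohexa-2,5-diene-1,4-dione | CC1=C(Cl)C(=O)C(C/C=C(\C)[C@@H](O)C[C@@]2(C)[C@H](C)CCC(=O)[C@@H]2C)=C(O)C1=O | target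

**Totals.** Total step count: 15. Longest linear sequence: 8 steps (steps 8–15; the cyclohexanone branch, steps 1–6 followed by 14 and 15, is equally long).

**Steps most likely to fail**

Step 11. Transmetalation of the α-branched, acid-labile stannane may be slow, so that protodestannylation or allylic transposition at palladium outruns coupling. The fallback avoids palladium and tin by a photochemical Danheiser benzannulation that sets out from ynol ether 17 and replaces steps 9 to 11. Commercial ethyl prop-1-enyl ether and oxalyl chloride give (2E)-3-ethoxy-2-methylprop-2-enoyl chloride F1, which diazomethane and Et3N convert into (3E)-1-diazo-4-ethoxy-3-methylbut-3-en-2-one F2. Irradiation of F2 in the presence of 17 effects Wolff rearrangement to (3E)-4-ethoxy-3-methylbuta-1,3-dien-1-one F3, which adds [2+2] to the ynol-ether triple bond to give 2-(but-2-yn-1-yl)-3-ethoxy-4-[(1E)-1-ethoxyprop-1-en-2-yl]cyclobut-2-en-1-one F4. Heating at 80–100 °C opens F4 to (3E,5E)-2-(but-2-yn-1-yl)-3,6-diethoxy-5-methylhexa-1,3,5-trien-1-one F5, which closes through the same C1–C2 bond to dienone 22 and enolises to phenol 23, where the route is rejoined.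

Step 14. Facial selectivity in the chromium-mediated addition may be poor, since the resident stereocenters are remote and everything depends on the ligand; the free phenol may also slow the coupling. The fallback changes metal and source of asymmetry and sets out from alkyne 24 and aldehyde 11. Hydrozirconation of 24 as in step 13 gives 25, which is transmetalated with Me2Zn to the O-zirconated methyl[(2E)-4-(3-chloro-2,5-diethoxy-6-hydroxy-4-methylphenyl)but-2-en-2-yl]zinc F6. F6 is added to 11 under catalysis by the enantiomer of 3-exo-morpholinoisoborneol that gives Re-face addition; alkenylzinc reagents add to aldehydes and not to ketones, so the route is rejoined directly at 28 without iodide 26.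

Step 10. Reduction may overrun to the chlorine-free cyclobutenone, or the vinylogous ester may hydrolyse under the protic conditions. The fallback sets out from 17 and reaches 19 in one step by [2+2] cycloaddition with chloroketene generated from chloroacetyl chloride and Et3N in Et2O at 0 °C, so that no reduction is needed; it makes no new compound (F0) and rejoins the route at 19.

**Further compounds**

F1 | step 11 | (2E)-3-ethoxy-2-methylprop-2-enoyl chloride | CCO/C=C(\C)C(Cl)=O
F2 | step 11 | (3E)-1-diazo-4-ethoxy-3-methylbut-3-en-2-one | CCO/C=C(\C)C(=O)C=[N+]=[N-]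
F3 | step 11 | (3E)-4-ethoxy-3-methylbuta-1,3-dien-1-one | CCO/C=C(\C)C=C=O
F4 | step 11 | 2-(but-2-yn-1-yl)-3-ethoxy-4-[(1E)-1-ethoxyprop-1-en-2-yl]cyclobut-2-en-1-one | CCO/C=C(\C)C1C(=O)C(CC#CC)=C1OCC
F5 | step 11 | (3E,5E)-2-(but-2-yn-1-yl)-3,6-diethoxy-5-methylhexa-1,3,5-trien-1-one | O=C=C(CC#CC)/C(OCC)=C\C(C)=C\OCC
F6 | step 14 | O-zirconated methyl[(2E)-4-(3-chloro-2,5-diethoxy-6-hydroxy-4-methylphenyl)but-2-en-2-yl]zinc | C/C(=C\Cc1c(O[Zr](Cl)(C2C=CC=C2)C2C=CC=C2)c(OCC)c(C)c(Cl)c1OCC)[Zn]C
F0 | step 10 | none | none
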